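The route rests on cutting the C7–C11 bond of the α-methylene-γ-lactone (ring O–C12–C11–C7–C6). The feature exploited is the oxygen on C8, vicinal to ring-fusion carbon C7: in the precursor C7 and C8 form a trans-epoxide and O6 carries a diethylphosphonoacetate. In one operation the C11 carbanion opens the epoxide at C7 (5-exo, inversion) and the resulting phosphono lactone is methylenated in the flask, which closes the lactone, sets C7, installs C13 and frees only the C8 hydroxyl for the 2-methylbutanoate. The ten-membered ring is closed afterwards by a Wittig union at C4=C5 and a Nozaki–Hiyama–Kishi cyclisation at C9–C10.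

Key step: step 6

Remark on the chemistry: atoms are numbered as in germacranolides (ring carbons C1–C10, lactone carbons C11 and C12, exocyclic methylene C13, formyl C14, hydroxymethyl C15), and these numbers are used for every intermediate.

Step 1
Reactants: 1 4-methoxybenzyl alcohol; 2 allyl bromide
Product: 3 allyl 4-methoxybenzyl ether
Conditions: NaH, Bu4NI (cat.), THF, 0 °C to rt
Reagents that add atoms: none
Why: Williamson ether synthesis of a primary alkoxide with a reactive allylic bromide gives the metathesis partner that carries the future C8, C9 and O9 as a PMB ether.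

Step 2
Reactants: 4 (S)-but-3-ene-1,2-diol
Product: 5 (S)-1-((tert-butyldimethylsilyl)oxy)but-3-en-2-ol
Conditions: TBSCl (1.05 equiv), imidazole, CH2Cl2, −20 °C
Reagents that add atoms: tert-butyldimethylsilyl chloride, CC(C)(C)[Si](C)(C)Cl
Why: Selective silylation of the less hindered primary hydroxyl leaves the C6 carbinol free, and the C6 stereocentre comes unchanged from the chiral pool.

Step 3
Reactants: 5 (S)-1-((tert-butyldimethylsilyl)oxy)but-3-en-2-ol; 3 allyl 4-methoxybenzyl ether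
Product: 6 (S,E)-1-((tert-butyldimethylsilyl)oxy)-5-((4-methoxybenzyl)oxy)pent-3-en-2-ol
Conditions: second-generation Hoveyda–Grubbs catalyst (5 mol %), 3 (3 equiv), CH2Cl2, 40 °C
Reagents that add atoms: none
Why: Olefin cross-metathesis of the secondary allylic alcohol with an excess of the allyl ether should give the (E)-C7=C8 alkene under thermodynamic control.

Step 4
Reactants: 6 (S,E)-1-((tert-butyldimethylsilyl)oxy)-5-((4-methoxybenzyl)oxy)pent-3-en-2-ol
Product: 7 (R)-2-((tert-butyldimethylsilyl)oxy)-1-((2R,3R)-3-(((4-methoxybenzyl)oxy)methyl)oxiran-2-yl)ethan-1-ol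
Conditions: Ti(OiPr)4 (20 mol %), (−)-diisopropyl D-tartrate (24 mol %), t-BuOOH, 4 Å MS, CH2Cl2, −20 °C
Reagents that add atoms: tert-butyl hydroperoxide, CC(C)(C)OO
Why: Sharpless asymmetric epoxidation of the secondary allylic alcohol in its matched (fast-reacting) sense, in which the D-tartrate catalyst delivers oxygen to the C7=C8 face that the (S)-carbinol also favours, should give the erythro trans-epoxy alcohol and so sets C7 and C8.

Step 5
Reactants: 7 (R)-2-((tert-butyldimethylsilyl)oxy)-1-((2R,3R)-3-(((4-methoxybenzyl)oxy)methyl)oxiran-2-yl)ethan-1-ol; 8 diethylphosphonoacetic acid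
Product: 9 (R)-2-((tert-butyldimethylsilyl)oxy)-1-((2S,3R)-3-(((4-methoxybenzyl)oxy)methyl)oxiran-2-yl)ethyl 2-(diethoxyphosphoryl)acetate
Conditions: DCC, DMAP (cat.), CH2Cl2, 0 °C to rt
Reagents that add atoms: none
Why: Steglich esterification places the C11–C12 unit on O6 under neutral conditions that leave the epoxide intact (the change of descriptor at the oxirane carbon is only a change of CIP priority).

Step 6
Reactants: 9 (R)-2-((tert-butyldimethylsilyl)oxy)-1-((2S,3R)-3-(((4-methoxybenzyl)oxy)methyl)oxiran-2-yl)ethyl 2-(diethoxyphosphoryl)acetate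
Product: 11 (4R,5S)-5-(((tert-butyldimethylsilyl)oxy)methyl)-4-((S)-1-hydroxy-2-((4-methoxybenzyl)oxy)ethyl)-3-methylenedihydrofuran-2(3H)-one, via phosphono lactone 10 (not isolated)
Conditions: NaH (1.05 equiv), THF/DMF, 0 to 50 °C; then (CH2O)n, 50 °C
Reagents that add atoms: formaldehyde (from paraformaldehyde), C=O
Why: NaH deprotonates C11 of the phosphonoacetate, the carbanion attacks C7 of the adjacent trans-epoxide from the face opposite to the C7–O bond (SN2), the C8 alkoxide that results is protonated by the more acidic C11–H of phosphono lactone 10, and the phosphonate anion so formed undergoes Horner–Wadsworth–Emmons olefination with formaldehyde to give the exocyclic C11=C13 bond. The closest known reaction types are the intramolecular alkylation of stabilised carbanions by epoxides (Stork-type epoxide cyclisation, here through an ester tether as in the carbamate and imidate openings of 2,3-epoxy alcohols at C2) and the epoxide-opening/formaldehyde-olefination sequence of phosphonoacetate anions that leads to α-methylene-γ-butyrolactones. The γ-lactone ring is closed in the 5-exo-tet mode by the C11–C7 bond. C7 is set by inversion at the epoxide carbon and therefore follows from the epoxide of step 4, C6 and C8 are not touched, and the trans relation of the C6 and C7 substituents on the lactone is the outcome. The step needs C-alkylation at C7 rather than 6-endo attack at C8 or O-alkylation to a ketene acetal: the collinear trajectory open to the exo mode on a trans-epoxide and the soft, phosphonate-stabilised carbanion should secure this, while the C9 PMB ether offers no group that could migrate to the C8 alkoxide. Only the C8 hydroxyl is left free, so the following acylation needs no differentiation of oxygens.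

Step 7
Reactants: 11 (4R,5S)-5-(((tert-butyldimethylsilyl)oxy)methyl)-4-((S)-1-hydroxy-2-((4-methoxybenzyl)oxy)ethyl)-3-methylenedihydrofuran-2(3H)-one; 12 (S)-2-methylbutanoic acid
Product: 13 (S)-1-((2S,3R)-2-(((tert-butyldimethylsilyl)oxy)methyl)-4-methylene-5-oxotetrahydrofuran-3-yl)-2-((4-methoxybenzyl)oxy)ethyl (S)-2-methylbutanoate
Conditions: DCC, DMAP (cat.), CH2Cl2, 0 °C
Reagents that add atoms: none
Why: Steglich esterification acylates the only free hydroxyl (C8) with the chiral-pool acid, whose α-stereocentre is not expected to epimerise under carbodiimide activation with catalytic DMAP in the cold.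

Step 8
Reactants: 13 (S)-1-((2S,3R)-2-(((tert-butyldimethylsilyl)oxy)methyl)-4-methylene-5-oxotetrahydrofuran-3-yl)-2-((4-methoxybenzyl)oxy)ethyl (S)-2-methylbutanoate
Product: 14 (S)-1-((2S,3S)-2-(hydroxymethyl)-4-methylene-5-oxotetrahydrofuran-3-yl)-2-((4-methoxybenzyl)oxy)ethyl (S)-2-methylbutanoate
Conditions: HF·pyridine, pyridine, THF, 0 °C to rt
Reagents that add atoms: none
Why: Buffered fluoride cleavage of the primary TBS ether spares the esters, the PMB ether and the base-sensitive α-methylene lactone (the descriptor change at the ring carbon is again only a priority change).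

Step 9
Reactants: 14 (S)-1-((2S,3S)-2-(hydroxymethyl)-4-methylene-5-oxotetrahydrofuran-3-yl)-2-((4-methoxybenzyl)oxy)ethyl (S)-2-methylbutanoate
Product: 15 (S)-1-((2S,3R)-2-formyl-4-methylene-5-oxotetrahydrofuran-3-yl)-2-((4-methoxybenzyl)oxy)ethyl (S)-2-methylbutanoate
Conditions: Dess–Martin periodinane, NaHCO3, CH2Cl2, 0 °C to rt
Reagents that add atoms: none
Why: Dess–Martin oxidation gives the C5 aldehyde under buffered, non-basic conditions, and C6 should hold because the trans-disubstituted lactone is the more stable epimer.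

Step 10
Reactants: 16 5-bromopent-1-ene; 17 (E)-but-2-enal
Product: 18 (E)-6-bromohex-2-enal
Conditions: second-generation Hoveyda–Grubbs catalyst (2 mol %), 17 (5 equiv), CH2Cl2, 40 °C
Reagents that add atoms: none
Why: Cross-metathesis of a terminal alkene with crotonaldehyde is a reliable entry to (E)-enals and supplies C1–C4, C10 and C14.

Step 11
Reactants: 18 (E)-6-bromohex-2-enal
Product: 19 (Z)-6-bromo-2-iodohex-2-enal
Conditions: I2, K2CO3, DMAP (cat.), THF/H2O (1:1), rt
Reagents that add atoms: iodine, II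
Why: α-Iodination of the enal by conjugate addition of DMAP, iodination of the enolate and elimination (Baylis–Hillman-type pathway) gives the (Z)-2-iodoenal, with iodine cis to the chain as the ring-cis C1=C10 bond requires.

Step 12
Reactants: 19 (Z)-6-bromo-2-iodohex-2-enal
Product: 20 (Z)-6-bromo-2-iodo-1,1-dimethoxyhex-2-ene
Conditions: HC(OMe)3, PPTS (cat.), MeOH, rt
Reagents that add atoms: trimethyl orthoformate, COC(OC)OC; methanol, CO
Why: Acid-catalysed acetalisation driven by the orthoformate masks C14 at the aldehyde oxidation level for all later carbonyl chemistry.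

Step 13
Reactants: 20 (Z)-6-bromo-2-iodo-1,1-dimethoxyhex-2-ene
Product: 21 ((Z)-5-iodo-6,6-dimethoxyhex-4-en-1-yl)triphenylphosphonium bromide
Conditions: PPh3, MeCN, 80 °C
Reagents that add atoms: triphenylphosphine, c1ccc(cc1)P(c1ccccc1)c1ccccc1
Why: SN2 quaternisation of triphenylphosphine by the primary bromide occurs without touching the vinyl iodide, which is inert in the absence of a transition metal.

Step 14
Reactants: 21 ((Z)-5-iodo-6,6-dimethoxyhex-4-en-1-yl)triphenylphosphonium bromide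
Product: 23 (Z)-6-iodo-7,7-dimethoxy-2-(triphenyl-λ5-phosphanylidene)hept-5-enal, via phosphorus ylide 22 (not isolated)
Conditions: NaN(SiMe3)2 (1.05 equiv), THF, −78 °C; then HCO2Et, −78 °C to rt
Reagents that add atoms: ethyl formate, CCOC=O
Why: C-Formylation of the non-stabilised ylide with ethyl formate, with the released ethoxide completing the proton transfer, gives the stabilised α-formyl ylide that carries C15 (ylide acylation).

Step 15
Reactants: 15 (S)-1-((2S,3R)-2-formyl-4-methylene-5-oxotetrahydrofuran-3-yl)-2-((4-methoxybenzyl)oxy)ethyl (S)-2-methylbutanoate; 23 (Z)-6-iodo-7,7-dimethoxy-2-(triphenyl-λ5-phosphanylidene)hept-5-enal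
Product: 24 (S)-1-((2R,3S)-2-((1E,5Z)-2-formyl-6-iodo-7,7-dimethoxyhepta-1,5-dien-1-yl)-4-methylene-5-oxotetrahydrofuran-3-yl)-2-((4-methoxybenzyl)oxy)ethyl (S)-2-methylbutanoate
Conditions: toluene, 80 °C
Reagents that add atoms: none
Why: Wittig olefination of the activated α-acyloxy aldehyde with a stabilised α-formyl ylide should give the (E)-enal, in which the formyl group (C15) is trans and the C3 chain cis to C6 as the ring-cis C4=C5 bond requires.

Step 16
Reactants: 24 (S)-1-((2R,3S)-2-((1E,5Z)-2-formyl-6-iodo-7,7-dimethoxyhepta-1,5-dien-1-yl)-4-methylene-5-oxotetrahydrofuran-3-yl)-2-((4-methoxybenzyl)oxy)ethyl (S)-2-methylbutanoate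
Product: 25 (S)-1-((2R,3S)-2-((1E,5Z)-2-(hydroxymethyl)-6-iodo-7,7-dimethoxyhepta-1,5-dien-1-yl)-4-methylene-5-oxotetrahydrofuran-3-yl)-2-((4-methoxybenzyl)oxy)ethyl (S)-2-methylbutanoate
Conditions: NaBH4, CeCl3·7H2O, MeOH, −78 °C
Reagents that add atoms: none
Why: Luche 1,2-reduction converts the enal into the C15 allylic alcohol while esters, lactone, acetal and the conjugated exocyclic methylene are left alone at low temperature.

Step 17
Reactants: 25 (S)-1-((2R,3S)-2-((1E,5Z)-2-(hydroxymethyl)-6-iodo-7,7-dimethoxyhepta-1,5-dien-1-yl)-4-methylene-5-oxotetrahydrofuran-3-yl)-2-((4-methoxybenzyl)oxy)ethyl (S)-2-methylbutanoate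
Product: 26 (S)-1-((2R,3S)-2-((1E,5Z)-6-iodo-7,7-dimethoxy-2-(((triethylsilyl)oxy)methyl)hepta-1,5-dien-1-yl)-4-methylene-5-oxotetrahydrofuran-3-yl)-2-((4-methoxybenzyl)oxy)ethyl (S)-2-methylbutanoate
Conditions: TESCl, imidazole, CH2Cl2, 0 °C
Reagents that add atoms: chlorotriethylsilane, CC[Si](CC)(CC)Cl
Why: Silylation of the primary allylic alcohol gives a TES ether that survives the oxidative and organochromium steps and falls together with the acetal at the end.

Step 18
Reactants: 26 (S)-1-((2R,3S)-2-((1E,5Z)-6-iodo-7,7-dimethoxy-2-(((triethylsilyl)oxy)methyl)hepta-1,5-dien-1-yl)-4-methylene-5-oxotetrahydrofuran-3-yl)-2-((4-methoxybenzyl)oxy)ethyl (S)-2-methylbutanoate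
Product: 27 (S)-2-hydroxy-1-((2R,3S)-2-((1E,5Z)-6-iodo-7,7-dimethoxy-2-(((triethylsilyl)oxy)methyl)hepta-1,5-dien-1-yl)-4-methylene-5-oxotetrahydrofuran-3-yl)ethyl (S)-2-methylbutanoate
Conditions: DDQ, CH2Cl2/pH 7 buffer, 0 °C; used at once
Reagents that add atoms: none
Why: Oxidative cleavage of the PMB ether by DDQ under buffered conditions frees the C9 hydroxyl without acid or base, and immediate use forestalls migration of the neighbouring 2-methylbutanoyl group.

Step 19
Reactants: 27 (S)-2-hydroxy-1-((2R,3S)-2-((1E,5Z)-6-iodo-7,7-dimethoxy-2-(((triethylsilyl)oxy)methyl)hepta-1,5-dien-1-yl)-4-methylene-5-oxotetrahydrofuran-3-yl)ethyl (S)-2-methylbutanoate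
Product: 28 (S)-1-((2R,3S)-2-((1E,5Z)-6-iodo-7,7-dimethoxy-2-(((triethylsilyl)oxy)methyl)hepta-1,5-dien-1-yl)-4-methylene-5-oxotetrahydrofuran-3-yl)-2-oxoethyl (S)-2-methylbutanoate
Conditions: Dess–Martin periodinane, NaHCO3, CH2Cl2, 0 °C
Reagents that add atoms: none
Why: Buffered Dess–Martin oxidation gives the α-acyloxy aldehyde at C9 without epimerising C8.

Step 20
Reactants: 28 (S)-1-((2R,3S)-2-((1E,5Z)-6-iodo-7,7-dimethoxy-2-(((triethylsilyl)oxy)methyl)hepta-1,5-dien-1-yl)-4-methylene-5-oxotetrahydrofuran-3-yl)-2-oxoethyl (S)-2-methylbutanoate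
Product: 29 (3aS,4S,5S,6E,10E,11aR)-6-(dimethoxymethyl)-5-hydroxy-3-methylene-2-oxo-10-(((triethylsilyl)oxy)methyl)-2,3,3a,4,5,8,9,11a-octahydrocyclodeca[b]furan-4-yl (S)-2-methylbutanoate
Conditions: CrCl2 (10 equiv), NiCl2 (cat.), DMSO/THF, rt, 2 mM
Reagents that add atoms: none
Why: Nozaki–Hiyama–Kishi cyclisation (nickel-catalysed insertion into the C10–I bond, transmetalation to chromium, addition to the C9 aldehyde) closes the ten-membered ring with retention of the C1=C10 geometry, and C9 should arise from a transition state with the C8–O bond anti to the forming C9–C10 bond and the carbonyl oxygen turned outward, which places O8 and O9 trans (9S).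

Step 21
Reactants: 29 (3aS,4S,5S,6E,10E,11aR)-6-(dimethoxymethyl)-5-hydroxy-3-methylene-2-oxo-10-(((triethylsilyl)oxy)methyl)-2,3,3a,4,5,8,9,11a-octahydrocyclodeca[b]furan-4-yl (S)-2-methylbutanoate
Product: 30 (3aS,4S,5S,6E,10E,11aR)-5-acetoxy-6-(dimethoxymethyl)-3-methylene-2-oxo-10-(((triethylsilyl)oxy)methyl)-2,3,3a,4,5,8,9,11a-octahydrocyclodeca[b]furan-4-yl (S)-2-methylbutanoate
Conditions: Ac2O, pyridine, DMAP (cat.), CH2Cl2, 0 °C
Reagents that add atoms: acetic anhydride, CC(=O)OC(C)=O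
Why: Acetylation of the only free hydroxyl (C9) by nucleophilic catalysis is run cold and short so that the adjacent 2-methylbutanoate does not migrate.

Step 22
Reactants: 30 (3aS,4S,5S,6E,10E,11aR)-5-acetoxy-6-(dimethoxymethyl)-3-methylene-2-oxo-10-(((triethylsilyl)oxy)methyl)-2,3,3a,4,5,8,9,11a-octahydrocyclodeca[b]furan-4-yl (S)-2-methylbutanoate
Product: 31 (3aS,4S,5S,6E,10E,11aR)-5-acetoxy-6-formyl-10-(hydroxymethyl)-3-methylene-2-oxo-2,3,3a,4,5,8,9,11a-octahydrocyclodeca[b]furan-4-yl (S)-2-methylbutanoate (CNP0247637.6)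
Conditions: AcOH/THF/H2O (3:1:1), rt
Reagents that add atoms: water, O
Why: Mild aqueous acid hydrolyses the conjugated dimethyl acetal to the C14 enal and cleaves the primary TES ether at C15 in one operation, under which both esters and the α-methylene lactone should be stable.

Compound list
1 | 4-methoxybenzyl alcohol | COc1ccc(CO)cc1 | starting material
2 | allyl bromide | C=CCBr | starting material
3 | allyl 4-methoxybenzyl ether | C=CCOCc1ccc(OC)cc1 | intermediate
4 | (S)-but-3-ene-1,2-diol | OC[C@@H](O)C=C | starting material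
5 | (S)-1-((tert-butyldimethylsilyl)oxy)but-3-en-2-ol | CC(C)(C)[Si](C)(C)OC[C@@H](O)C=C | intermediate
6 | (S,E)-1-((tert-butyldimethylsilyl)oxy)-5-((4-methoxybenzyl)oxy)pent-3-en-2-ol | CC(C)(C)[Si](C)(C)OC[C@@H](O)/C=C/COCc1ccc(OC)cc1 | intermediate
7 | (R)-2-((tert-butyldimethylsilyl)oxy)-1-((2R,3R)-3-(((4-methoxybenzyl)oxy)methyl)oxiran-2-yl)ethan-1-ol | CC(C)(C)[Si](C)(C)OC[C@@H](O)[C@H]1O[C@@H]1COCc1ccc(OC)cc1 | intermediate
8 | diethylphosphonoacetic acid | CCOP(=O)(CC(=O)O)OCC | starting material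
9 | (R)-2-((tert-butyldimethylsilyl)oxy)-1-((2S,3R)-3-(((4-methoxybenzyl)oxy)methyl)oxiran-2-yl)ethyl 2-(diethoxyphosphoryl)acetate | CCOP(=O)(OCC)CC(=O)O[C@H](CO[Si](C)(C)C(C)(C)C)[C@H]1O[C@@H]1COCc1ccc(OC)cc1 | intermediate
10 | diethyl ((4R,5S)-5-(((tert-butyldimethylsilyl)oxy)methyl)-4-((S)-1-hydroxy-2-((4-methoxybenzyl)oxy)ethyl)-2-oxotetrahydrofuran-3-yl)phosphonate (C3 epimers, present as its sodium salt) | O=C1O[C@H](CO[Si](C)(C)C(C)(C)C)[C@@H]([C@H](O)COCc2ccc(OC)cc2)C1P(=O)(OCC)OCC | intermediate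
11 | (4R,5S)-5-(((tert-butyldimethylsilyl)oxy)methyl)-4-((S)-1-hydroxy-2-((4-methoxybenzyl)oxy)ethyl)-3-methylenedihydrofuran-2(3H)-one | C=C1C(=O)O[C@H](CO[Si](C)(C)C(C)(C)C)[C@H]1[C@H](O)COCc1ccc(OC)cc1 | intermediate
12 | (S)-2-methylbutanoic acid | CC[C@H](C)C(=O)O | starting material
13 | (S)-1-((2S,3R)-2-(((tert-butyldimethylsilyl)oxy)methyl)-4-methylene-5-oxotetrahydrofuran-3-yl)-2-((4-methoxybenzyl)oxy)ethyl (S)-2-methylbutanoate | C=C1C(=O)O[C@H](CO[Si](C)(C)C(C)(C)C)[C@H]1[C@H](OC(=O)[C@@H](C)CC)COCc1ccc(OC)cc1 | intermediate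
14 | (S)-1-((2S,3S)-2-(hydroxymethyl)-4-methylene-5-oxotetrahydrofuran-3-yl)-2-((4-methoxybenzyl)oxy)ethyl (S)-2-methylbutanoate | C=C1C(=O)O[C@H](CO)[C@H]1[C@H](OC(=O)[C@@H](C)CC)COCc1ccc(OC)cc1 | intermediate
15 | (S)-1-((2S,3R)-2-formyl-4-methylene-5-oxotetrahydrofuran-3-yl)-2-((4-methoxybenzyl)oxy)ethyl (S)-2-methylbutanoate | C=C1C(=O)O[C@H](C=O)[C@H]1[C@H](OC(=O)[C@@H](C)CC)COCc1ccc(OC)cc1 | intermediate
16 | 5-bromopent-1-ene | C=CCCCBr | starting material
17 | (E)-but-2-enal (crotonaldehyde) | C/C=C/C=O | starting material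
18 | (E)-6-bromohex-2-enal | O=C/C=C/CCCBr | intermediate
19 | (Z)-6-bromo-2-iodohex-2-enal | O=C/C(I)=C/CCCBr | intermediate
20 | (Z)-6-bromo-2-iodo-1,1-dimethoxyhex-2-ene | COC(OC)/C(I)=C/CCCBr | intermediate
21 | ((Z)-5-iodo-6,6-dimethoxyhex-4-en-1-yl)triphenylphosphonium bromide | COC(OC)/C(I)=C/CCC[P+](c1ccccc1)(c1ccccc1)c1ccccc1.[Br-] | intermediate
22 | ((Z)-5-iodo-6,6-dimethoxyhex-4-en-1-ylidene)triphenyl-λ5-phosphane | COC(OC)/C(I)=C/CCC=P(c1ccccc1)(c1ccccc1)c1ccccc1 | intermediate
23 | (Z)-6-iodo-7,7-dimethoxy-2-(triphenyl-λ5-phosphanylidene)hept-5-enal | COC(OC)/C(I)=C/CCC(C=O)=P(c1ccccc1)(c1ccccc1)c1ccccc1 | intermediate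
24 | (S)-1-((2R,3S)-2-((1E,5Z)-2-formyl-6-iodo-7,7-dimethoxyhepta-1,5-dien-1-yl)-4-methylene-5-oxotetrahydrofuran-3-yl)-2-((4-methoxybenzyl)oxy)ethyl (S)-2-methylbutanoate | C=C1C(=O)O[C@H](/C=C(/C=O)CC/C=C(\I)C(OC)OC)[C@H]1[C@H](OC(=O)[C@@H](C)CC)COCc1ccc(OC)cc1 | intermediate
25 | (S)-1-((2R,3S)-2-((1E,5Z)-2-(hydroxymethyl)-6-iodo-7,7-dimethoxyhepta-1,5-dien-1-yl)-4-methylene-5-oxotetrahydrofuran-3-yl)-2-((4-methoxybenzyl)oxy)ethyl (S)-2-methylbutanoate | C=C1C(=O)O[C@H](/C=C(/CO)CC/C=C(\I)C(OC)OC)[C@H]1[C@H](OC(=O)[C@@H](C)CC)COCc1ccc(OC)cc1 | intermediate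
26 | (S)-1-((2R,3S)-2-((1E,5Z)-6-iodo-7,7-dimethoxy-2-(((triethylsilyl)oxy)methyl)hepta-1,5-dien-1-yl)-4-methylene-5-oxotetrahydrofuran-3-yl)-2-((4-methoxybenzyl)oxy)ethyl (S)-2-methylbutanoate | C=C1C(=O)O[C@H](/C=C(/CO[Si](CC)(CC)CC)CC/C=C(\I)C(OC)OC)[C@H]1[C@H](OC(=O)[C@@H](C)CC)COCc1ccc(OC)cc1 | intermediate
27 | (S)-2-hydroxy-1-((2R,3S)-2-((1E,5Z)-6-iodo-7,7-dimethoxy-2-(((triethylsilyl)oxy)methyl)hepta-1,5-dien-1-yl)-4-methylene-5-oxotetrahydrofuran-3-yl)ethyl (S)-2-methylbutanoate | C=C1C(=O)O[C@H](/C=C(/CO[Si](CC)(CC)CC)CC/C=C(\I)C(OC)OC)[C@H]1[C@H](OC(=O)[C@@H](C)CC)CO | intermediate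
28 | (S)-1-((2R,3S)-2-((1E,5Z)-6-iodo-7,7-dimethoxy-2-(((triethylsilyl)oxy)methyl)hepta-1,5-dien-1-yl)-4-methylene-5-oxotetrahydrofuran-3-yl)-2-oxoethyl (S)-2-methylbutanoate | C=C1C(=O)O[C@H](/C=C(/CO[Si](CC)(CC)CC)CC/C=C(\I)C(OC)OC)[C@H]1[C@H](OC(=O)[C@@H](C)CC)C=O | intermediate
29 | (3aS,4S,5S,6E,10E,11aR)-6-(dimethoxymethyl)-5-hydroxy-3-methylene-2-oxo-10-(((triethylsilyl)oxy)methyl)-2,3,3a,4,5,8,9,11a-octahydrocyclodeca[b]furan-4-yl (S)-2-methylbutanoate | C=C1C(=O)O[C@@H]2/C=C(/CO[Si](CC)(CC)CC)CC/C=C(/C(OC)OC)[C@H](O)[C@@H](OC(=O)[C@@H](C)CC)[C@@H]12 | intermediate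
30 | (3aS,4S,5S,6E,10E,11aR)-5-acetoxy-6-(dimethoxymethyl)-3-methylene-2-oxo-10-(((triethylsilyl)oxy)methyl)-2,3,3a,4,5,8,9,11a-octahydrocyclodeca[b]furan-4-yl (S)-2-methylbutanoate | C=C1C(=O)O[C@@H]2/C=C(/CO[Si](CC)(CC)CC)CC/C=C(/C(OC)OC)[C@H](OC(C)=O)[C@@H](OC(=O)[C@@H](C)CC)[C@@H]12 | intermediate
31 | (3aS,4S,5S,6E,10E,11aR)-5-acetoxy-6-formyl-10-(hydroxymethyl)-3-methylene-2-oxo-2,3,3a,4,5,8,9,11a-octahydrocyclodeca[b]furan-4-yl (S)-2-methylbutanoate | C=C1C(=O)O[C@@H]2/C=C(/CO)CC/C=C(/C=O)[C@H](OC(C)=O)[C@@H](OC(=O)[C@@H](C)CC)[C@@H]12 | target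

Total step count: 22. Longest linear sequence: 16 steps (steps 2–9 and 15–22, from diol 4).

Steps most likely to fail

1. Step 6 (key step). The phosphonate carbanion may alkylate through oxygen or attack C8 in the 6-endo mode. It may also cyclise too slowly, because the ester must reach its s-cis rotamer, so that acyl transfer or decomposition of the epoxide competes. The fallback sets out from epoxy alcohol 7 and returns at 11. It changes both the nucleophile and the way C13 is brought in. Esterification of 7 with mono-allyl malonate (DCC, DMAP) gives allyl malonate F1. The softer malonate carbanion (Cs2CO3, DMF), for which intramolecular C-alkylation by epoxides is classical, closes the same C11–C7 bond to give allyl ester lactone F2. Pd(PPh3)4 and pyrrolidine remove the allyl group to give carboxylic acid F3. Decarboxylative Mannich methylenation of F3 (aqueous formaldehyde, Et2NH, then AcOH/NaOAc) gives 11.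

2. Step 20. The vinylchromium species may add to the other face of the C9 aldehyde, since the open-chain Felkin–Anh/Cornforth preference would place O8 and O9 cis. Oligomerisation may also compete if dilution is insufficient. The fallback sets out from 28 and returns at 30. If the cyclisation delivers the C9 epimer, 9-epi alcohol F4, the substrate-controlled addition is corrected by an SN2 displacement. Mitsunobu reaction of F4 with acetic acid (PPh3, DIAD, toluene, 0 °C) inverts C9 and installs the acetate in one operation.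

3. Step 15. The hindered, weakly nucleophilic formyl ylide may olefinate too slowly at the temperature the α-acyloxy aldehyde tolerates, with epimerisation at C6 or decomposition. The fallback sets out from 15, uses ylide 23, and returns at 24. It replaces carbonyl olefination at C4=C5 by olefin metathesis. Non-basic Takai–Lombardo methylenation of 15 (Zn, CH2Br2, TiCl4, THF, 0 °C) gives vinyl lactone F5. Ylide 23 and aqueous formaldehyde give 2-substituted acrolein F6. Cross-metathesis of F5 with F6 (second-generation Hoveyda–Grubbs catalyst, CH2Cl2, 40 °C) should form the C4=C5 bond as the (E)-enal 24.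

Further compounds
F1 | step 6 | allyl (R)-2-((tert-butyldimethylsilyl)oxy)-1-((2S,3R)-3-(((4-methoxybenzyl)oxy)methyl)oxiran-2-yl)ethyl malonate | C=CCOC(=O)CC(=O)O[C@H](CO[Si](C)(C)C(C)(C)C)[C@H]1O[C@@H]1COCc1ccc(OC)cc1
F2 | step 6 | allyl (4R,5S)-5-(((tert-butyldimethylsilyl)oxy)methyl)-4-((S)-1-hydroxy-2-((4-methoxybenzyl)oxy)ethyl)-2-oxotetrahydrofuran-3-carboxylate (C3 epimers) | C=CCOC(=O)C1C(=O)O[C@H](CO[Si](C)(C)C(C)(C)C)[C@H]1[C@H](O)COCc1ccc(OC)cc1
F3 | step 6 | (4R,5S)-5-(((tert-butyldimethylsilyl)oxy)methyl)-4-((S)-1-hydroxy-2-((4-methoxybenzyl)oxy)ethyl)-2-oxotetrahydrofuran-3-carboxylic acid (C3 epimers) | OC(=O)C1C(=O)O[C@H](CO[Si](C)(C)C(C)(C)C)[C@H]1[C@H](O)COCc1ccc(OC)cc1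
F4 | step 20 | (3aS,4S,5R,6E,10E,11aR)-6-(dimethoxymethyl)-5-hydroxy-3-methylene-2-oxo-10-(((triethylsilyl)oxy)methyl)-2,3,3a,4,5,8,9,11a-octahydrocyclodeca[b]furan-4-yl (S)-2-methylbutanoate | C=C1C(=O)O[C@@H]2/C=C(/CO[Si](CC)(CC)CC)CC/C=C(/C(OC)OC)[C@@H](O)[C@@H](OC(=O)[C@@H](C)CC)[C@@H]12
F5 | step 15 | (S)-2-((4-methoxybenzyl)oxy)-1-((2R,3S)-4-methylene-5-oxo-2-vinyltetrahydrofuran-3-yl)ethyl (S)-2-methylbutanoate | C=C1C(=O)O[C@H](C=C)[C@H]1[C@H](OC(=O)[C@@H](C)CC)COCc1ccc(OC)cc1
F6 | step 15 | (Z)-6-iodo-7,7-dimethoxy-2-methylenehept-5-enal | C=C(C=O)CC/C=C(\I)C(OC)OC
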